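(All runs were computed from invented constants.)

1. Dissolved at saturation, reagent amounts to 9.52 % of the flask's charge and 18.2 % of the summer charge, while each substrate costs one reagent, either directly to isomer of the product or through tautomer to target.

| setting | summer | flask |
|---|---|---|
| substrate | 1.1 M | 2.1 M |
| gas | 200 mM (held) | 200 mM (held) |
| remark | run made earlier |  |
| time |  | 6.0 h |
summer run (percent of the substrate charged)

| time / h | target / % | substrate / % |
|---|---|---|
| 0.500 | 0 | 87 |
| 0.833 | 1 | 79 |
| 1.33 | 3 | 69 |
| 2.00 | 6 | 51 |
| 4.00 | 17 | 30 |
| 6.00 | 24 | 16 |

(readings scatter by 1.5 percentage points)
- at the start none of reagent is dissolved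
- what was read earlier has a scatter of 1.5 percentage points, one standard deviation
- reactions considered so far: substrate + reagent -> isomer of the product; gas <-> reagent; reagent + tautomer -> target; substrate <-> tautomer
1. target at 6.0 h, in percent of the substrate charged
2. concentration of reagent in solution at 6.0 h, in percent of saturation

2. The summer substrate readings fall roughly in a pseudo-first-order way, and the last of them gives 0.305 h⁻¹. The flask's saturation share divided by this rate is the drain time, the hours in which the charge would empty a saturated solution without refill if each substrate lost took its reagent at once: 0.312 h. With only part of the charge still open (substrate plus tautomer), it is that time divided by the part. It is far shorter than 6.0 h, so the gas must carry the flask.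

3. Fast extreme: refill holds reagent at 200 mM in both the summer run and the flask, so the flask repeats the summer percentages, with target at 24 %.

4. Slow extreme: gas delivers no more moles per hour than the summer took, so 6.0 h in the flask counts as 3.14 h of summer time. Target then lies between the summer readings 6 % and 17 %.

5. Tautomer forms without reagent and keeps its full clock, so this reckoning puts the flask's target above the slow extreme, toward 24 %, and its reagent clearly under saturation at 6.0 h.

6. The forecast gives 24 % and 93 %, holding that “reagent should have recovered to near saturation”. It differs from this reckoning on reagent.

The flask gives target 23.5 % and reagent 59.4 % of saturation.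

    substrate + reagent → isomer of the product (k = 0.0250 M⁻¹ min⁻¹)
    gas ⇌ reagent, rate k2*(csat - [reagent]) (kL = 0.0370 min⁻¹)
    reagent + tautomer → target (k = 0.0350 M⁻¹ min⁻¹)
    substrate ⇌ tautomer (K = 1.70, k = 0.00310 min⁻¹)

At 6.0 h the flask's open part is 38.3 %, so the drain time is 0.814 h. The refill time, one over the constant of the step from gas to reagent, is 0.450 h. Drain time over the sum of both times gives a reckoned 64.4 % of saturation. The same flask read at 15 h has an open part of 2.83 % and a drain time of 11.0 h, which gives 96.1 %. Its reagent stands at 94.6 % of saturation.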